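Rings A (C21–C13–C14–C17–C20) and B (C13=C12–C16–C15–C14) share the C13–C14 bond, and alkene carbon C13 sits on quaternary C21. Both rings are therefore disconnected in one carbonylative (2+2+1) cycloaddition: an alkyne C12≡C13 and a C14=C15 vinyl group, both held on C21 of a piperidin-4-one, are joined with CO (C16), forming C13–C14, C15–C16 and C16–C12 and setting C14. The precursor is an N-methoxycarbonyl 3-(4-silyloxybutynyl)-3-(2-methylidenebut-3-enyl)piperidin-4-one whose C21 centre comes from an auxiliary-controlled β-keto ester alkylation. Afterwards C16 is deoxygenated, C17 hydroborated, ring C closed by C9 enolate alkylation, and C6 elaborated.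

Key step: step 10

Numbering: C21 = quaternary piperidine carbon; C6 = piperidine carbonyl carbon; C9 = its CH2 neighbour; C12=C13 = ring B alkene (C13 on C21); C14 = ring-fusion methine; C15, C16 = ring B CH2 groups; C17, C18 = ring A methine and its CH2O carbon; C20 = ring A CH2; C11, C10 = the two-carbon arm on C12; C1′–C5′ = side chain on C6 (C3′ carbinol); ring C = C21–C6–C9–C10–C11–C12–C13.
Remark: nitrogen is carried as a methyl carbamate (non-basic toward rhodium and alkyl halides) and becomes N-methyl in the last step; the C10 oxygen is a tert-butyldiphenylsilyl ether so that it survives the ketal hydrolysis.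
Remark: in step 5 the alkylated face depends on the lithium ligand set; L-valine ester with HMPA is written, and the D-auxiliary is used instead if correlation of 9 shows the other sense.

Step 1
Reactants: 1 isoprene
Product: 2 (E)-1,4-dibromo-2-methylbut-2-ene
Conditions: Br2 (1.0 equiv), CH2Cl2, −25 → 0 °C
Reagents that add atoms: bromine, BrBr
Why: Electrophilic bromination of the 1,3-diene, where equilibration of the allylic dibromides should leave the conjugate 1,4-adduct as the main product.

Step 2
Reactants: 2 (E)-1,4-dibromo-2-methylbut-2-ene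
Product: 3 2-(bromomethyl)buta-1,3-diene
Conditions: DMPU, 120 °C, reduced pressure, product distilled out as formed
Reagents that add atoms: none
Why: Vinylogous E2 (1,4-dehydrobromination: methyl proton and remote allylic bromide) should give the cross-conjugated bromodiene, protected from dimerisation by immediate distillation.

Step 3
Reactants: 4 methyl 4-oxopiperidine-3-carboxylate hydrochloride
Product: 5 dimethyl 4-oxopiperidine-1,3-dicarboxylate
Conditions: MeOCOCl, NaHCO3, CH2Cl2/H2O, 0 → 25 °C
Reagents that add atoms: methyl chloroformate, COC(Cl)=O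
Why: Schotten–Baumann N-acylation, in which the secondary amine outcompetes the enolised keto ester under aqueous bicarbonate.

Step 4
Reactants: 5 dimethyl 4-oxopiperidine-1,3-dicarboxylate; 6 L-valine tert-butyl ester hydrochloride
Product: 7 dimethyl 4-{[(2S)-1-tert-butoxy-3-methyl-1-oxobutan-2-yl]amino}-5,6-dihydropyridine-1,3(2H)-dicarboxylate
Conditions: NaOAc (1.0 equiv), 4 Å molecular sieves, toluene, 60 °C
Reagents that add atoms: none
Why: Condensation of a β-keto ester with a primary amine gives the hydrogen-bonded enamino ester (vinylogous carbamate), driven by removal of water.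

Step 5
Reactants: 7 dimethyl 4-{[(2S)-1-tert-butoxy-3-methyl-1-oxobutan-2-yl]amino}-5,6-dihydropyridine-1,3(2H)-dicarboxylate; 3 2-(bromomethyl)buta-1,3-diene
Product: 9 dimethyl (3R)-3-(2-methylidenebut-3-en-1-yl)-4-oxopiperidine-1,3-dicarboxylate, via C21-alkylated valine imine 8 (not isolated)
Conditions: LiN(iPr)2, toluene, −78 °C; HMPA; 3, −78 → −40 °C; then 1 M aq. HCl, THF, 0 °C
Reagents that add atoms: water, O
Why: Chiral lithio-enamine alkylation, in which the chelated valine ester shields one face of the aza-enolate so that the allylic bromide sets quaternary C21 (R), and mild acid hydrolysis releases the auxiliary.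

Step 6
Reactants: 9 dimethyl (3R)-3-(2-methylidenebut-3-en-1-yl)-4-oxopiperidine-1,3-dicarboxylate
Product: 10 dimethyl (6R)-6-(2-methylidenebut-3-en-1-yl)-1,4-dioxa-8-azaspiro[4.5]decane-6,8-dicarboxylate
Conditions: (Me3SiOCH2)2, Me3SiOTf (5 mol %), CH2Cl2, −78 → −20 °C
Reagents that add atoms: 1,2-bis(trimethylsilyloxy)ethane, C[Si](C)(C)OCCO[Si](C)(C)C
Why: Silyl-triflate-catalysed ketalization, driven by loss of hexamethyldisiloxane, masks the hindered C6 ketone at a temperature the diene tolerates.

Step 7
Reactants: 10 dimethyl (6R)-6-(2-methylidenebut-3-en-1-yl)-1,4-dioxa-8-azaspiro[4.5]decane-6,8-dicarboxylate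
Product: 12 methyl (6R)-6-ethynyl-6-(2-methylidenebut-3-en-1-yl)-1,4-dioxa-8-azaspiro[4.5]decane-8-carboxylate, via neopentyl aldehyde 11 (not isolated)
Conditions: iBu2AlH (1.2 equiv), CH2Cl2, −78 °C; then MeOH, K2CO3, dimethyl (1-diazo-2-oxopropyl)phosphonate, −78 → 25 °C
Reagents that add atoms: dimethyl (1-diazo-2-oxopropyl)phosphonate, COP(=O)(OC)C(=[N+]=[N-])C(C)=O
Why: Partial hydride reduction of the α-quaternary ester to the aluminium hemiacetal, then Ohira–Bestmann (Seyferth–Gilbert) homologation of the non-enolisable aldehyde in the same flask; the carbamate is less electrophilic than the ester at −78 °C.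

Step 8
Reactants: 12 methyl (6R)-6-ethynyl-6-(2-methylidenebut-3-en-1-yl)-1,4-dioxa-8-azaspiro[4.5]decane-8-carboxylate; 13 (2-bromoethoxy)(tert-butyl)diphenylsilane
Product: 14 methyl (6R)-6-{4-[(tert-butyldiphenylsilyl)oxy]but-1-yn-1-yl}-6-(2-methylidenebut-3-en-1-yl)-1,4-dioxa-8-azaspiro[4.5]decane-8-carboxylate
Conditions: LiN(iPr)2, THF, −78 °C; 13, DMPU, −78 → 25 °C
Reagents that add atoms: none
Why: SN2 alkylation of the lithium acetylide with a primary bromide in a dipolar medium; the amide base spares the carbamate and the diene.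

Step 9
Reactants: 14 methyl (6R)-6-{4-[(tert-butyldiphenylsilyl)oxy]but-1-yn-1-yl}-6-(2-methylidenebut-3-en-1-yl)-1,4-dioxa-8-azaspiro[4.5]decane-8-carboxylate
Product: 15 methyl (3R)-3-{4-[(tert-butyldiphenylsilyl)oxy]but-1-yn-1-yl}-3-(2-methylidenebut-3-en-1-yl)-4-oxopiperidine-1-carboxylate
Conditions: TsOH·H2O (cat.), acetone/H2O, 50 °C
Reagents that add atoms: water, O
Why: Acid-catalysed ketal hydrolysis; the diphenyl-substituted silyl ether, the carbamate and the diene should survive dilute aqueous acid.

Step 10
Reactants: 15 methyl (3R)-3-{4-[(tert-butyldiphenylsilyl)oxy]but-1-yn-1-yl}-3-(2-methylidenebut-3-en-1-yl)-4-oxopiperidine-1-carboxylate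
Product: 16 spiro enone: methyl 4-oxopiperidine-1-carboxylate spiro-linked at C21 to the ring A/ring B bicyclo[3.3.0]oct-1-en-3-one (C16 ketone; C12=C13; C17=C18 methylidene; 2-(tert-butyldiphenylsilyloxy)ethyl on C12; H14 on the ring A face opposite C6)
Conditions: [Rh(CO)2Cl]2 (5 mol %), CO (1 atm), ClCH2CH2Cl, 80 °C
Reagents that add atoms: carbon monoxide, [C-]#[O+]
Why: Monovalent rhodium binds the alkyne and the 1,3-diene, oxidative cyclisation of C12≡C13 with the C14=C15 vinyl group gives a rhodacyclopentene (C13–C14 bond), and CO insertion followed by reductive elimination forms C15–C16 and C16–C12; the closest known reaction type is the rhodium-catalysed dienyl Pauson–Khand (2+2+1) cycloaddition of 1,3-diene-ynes. Ring A closes in the exo mode of a 1,6-enyne, helped by the fully substituted propargylic C21, and ring B closes as the cyclopentenone of the carbonylative event. The single new stereocentre C14 is controlled by C21: the flat C6 carbonyl is the smaller spiro flank and should take the concave side next to the C11 arm, so ring B folds toward C6 and H14 ends on the face of the N-CH2 flank. The step needs carbonylation to outrun cycloisomerisation and the C14=C15 alkene to react instead of C17=C18; the CO atmosphere serves the first, and the tether secures the second because C17=C18 could only close a four-membered ring and a (4+2) mode would need a bridgehead alkene, while the carbamate keeps nitrogen off rhodium. The cross-conjugated C17=C18 alkene should accelerate the reaction by diene coordination and survives as the handle for C18. Any C14 epimer is removed by chromatography.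

Step 11
Reactants: 16 spiro enone
Product: 17 spiro enone alcohol: as 16 with the C6 ketone reduced to CH–OH (both C6 epimers)
Conditions: NaBH4, MeOH/CH2Cl2 (1:1), −78 °C
Reagents that add atoms: none
Why: Chemoselective borohydride reduction, since the saturated ketone should react far faster than the fully substituted cyclopentenone at low temperature; C6 is thereby masked against dithiol and borane, and its configuration is irrelevant.

Step 12
Reactants: 17 spiro enone alcohol
Product: 18 dithiolane: as 17 with C16 as its 1,3-dithiolane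
Conditions: HSCH2CH2SH, BF3·OEt2 (0.5 equiv), CH2Cl2, −20 → 0 °C
Reagents that add atoms: ethane-1,2-dithiol, SCCS
Why: Lewis-acid dithioketalization of the only carbonyl left; C13 is fully substituted, so conjugate thiol addition and alkene migration should not compete, and short cold contact spares the methylidene.

Step 13
Reactants: 18 dithiolane
Product: 20 diol: as 18 with C17(H)–CH2OH in place of the methylidene (H17 cis to H14; C18 on the ring A face of C6), via B-alkyl-9-BBN adduct 19 (not isolated)
Conditions: 9-BBN (3 equiv), THF, 0 → 25 °C; then NaOH, H2O2, 0 °C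
Reagents that add atoms: hydrogen peroxide, OO
Why: Anti-Markovnikov hydroboration–oxidation, in which the bulky borane should approach from the convex face of the diquinane (the H14 side, away from C15 and the C6 flank), placing H17 cis to H14.

Step 14
Reactants: 20 diol
Product: 21 C18 pivalate of 20
Conditions: tBuCOCl, pyridine, CH2Cl2, 0 °C
Reagents that add atoms: pivaloyl chloride, CC(C)(C)C(Cl)=O
Why: Selective acylation of the primary alcohol over the neopentyl secondary C6 carbinol.

Step 15
Reactants: 21 C18 pivalate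
Product: 22 as 21 with C16 as CH2 (dithiolane removed; C12=C13 retained)
Conditions: Raney Ni (W-2), EtOH, reflux
Reagents that add atoms: none
Why: Mozingo desulfurization; the tetrasubstituted C12=C13 alkene is the only C=C left and should be inert to the nickel.

Step 16
Reactants: 22 C16-deoxy alcohol
Product: 23 C6 ketone: as 22 with the C6 carbinol oxidised
Conditions: Dess–Martin periodinane, CH2Cl2, 25 °C
Reagents that add atoms: none
Why: Dess–Martin oxidation of the only free alcohol restores the ketone needed for ring C.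

Step 17
Reactants: 23 C6 ketone
Product: 24 C10 alcohol: as 23 with the silyl ether cleaved
Conditions: Bu4NF, THF, 0 → 25 °C
Reagents that add atoms: none
Why: Fluoride-induced desilylation; the pivalate and the carbamate are stable to it.

Step 18
Reactants: 24 C10 alcohol
Product: 25 C10 iodide: as 24 with CH2CH2I on C12
Conditions: I2, PPh3, imidazole, CH2Cl2, 0 → 25 °C
Reagents that add atoms: iodine, II
Why: Appel-type iodination of the primary alcohol under neutral conditions.

Step 19
Reactants: 25 C10 iodide
Product: 26 tetracyclic ketone: rings A, B and C with the N-methoxycarbonyl piperidine; C6 ketone bridging C21 and C9; C18 pivalate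
Conditions: KN(SiMe3)2 (1.05 equiv), THF (0.01 M), −78 → 0 °C
Reagents that add atoms: none
Why: Intramolecular enolate alkylation (7-exo-tet): the ketone can enolise only toward C9, the cis C12=C13 alkene holds the iodoethyl arm over the piperidone, and the bridge allows only one configuration at C9.

Step 20
Reactants: 26 tetracyclic ketone
Product: 28 C6 aldehyde: as 26 with C6(H)–CHO (both C6 epimers), via methyl enol ether 27 (not isolated)
Conditions: Ph3P(Cl)CH2OMe, KOtBu, THF, 0 → 50 °C; then 2 M aq. HCl, THF, 25 °C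
Reagents that add atoms: (methoxymethyl)triphenylphosphonium chloride, COC[P+](c1ccccc1)(c1ccccc1)c1ccccc1.[Cl-]; water, O
Why: Wittig methoxymethylenation of the non-enolisable bridging ketone, then enol ether hydrolysis, a one-carbon homologation that supplies C1′.

Step 21
Reactants: 28 C6 aldehyde
Product: 29 hydroxymethyl aldehyde: as 28 with quaternary C6 bearing CHO on the piperidine side and CH2OH on the side of the C10–C13 bridge
Conditions: 37% aq. HCHO (excess), K2CO3, MeOH/THF, 25 → 40 °C
Reagents that add atoms: formaldehyde, C=O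
Why: Crossed aldol hydroxymethylation of the α-branched aldehyde; formaldehyde should add to the exocyclic C6 enolate from the carbocyclic-bridge face, where sp2 C13 carries no axial hydrogen, and not over the piperidine with its two syn-axial N-CH2 hydrogens.

Step 22
Reactants: 29 hydroxymethyl aldehyde
Product: 30 bis-pivalate aldehyde: C6–CH2OH pivalate of 29
Conditions: tBuCOCl, pyridine, 4-(dimethylamino)pyridine (cat.), CH2Cl2, 0 → 25 °C
Reagents that add atoms: pivaloyl chloride, CC(C)(C)C(Cl)=O
Why: Nucleophile-catalysed acylation of the neopentyl alcohol shuts off retro-aldol loss of formaldehyde in the basic olefination.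

Step 23
Reactants: 30 bis-pivalate aldehyde
Product: 31 (E)-enone: as 30 with C6–CH=CH–C(=O)–CH2CH3 in place of CHO
Conditions: (EtO)2P(O)CH2C(O)Et, NaH, THF, 0 → 40 °C
Reagents that add atoms: diethyl (2-oxobutyl)phosphonate, CCC(=O)CP(=O)(OCC)OCC
Why: Horner–Wadsworth–Emmons olefination of a non-enolisable aldehyde with a β-keto phosphonate anion, which should be E-selective and nucleophilic enough for the hindered carbonyl.

Step 24
Reactants: 31 (E)-enone
Product: 32 (S)-allylic alcohol: as 31 with the C3′ ketone reduced to the (S)-carbinol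
Conditions: (R)-1-methyl-3,3-diphenyltetrahydro-1H,3H-pyrrolo[1,2-c][1,3,2]oxazaborole (20 mol %), catecholborane, toluene, −78 °C
Reagents that add atoms: none
Why: Corey–Bakshi–Shibata reduction, in which the alkenyl group is the large and ethyl the small substituent, so the (R)-catalyst should give the (S)-carbinol under catalyst control.

Step 25
Reactants: 32 (S)-allylic alcohol
Product: 33 saturated (S)-carbinol: as 32 with a C1′–C2′ single bond
Conditions: H2 (1 atm), 10% Pd on carbon, EtOAc, 25 °C
Reagents that add atoms: none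
Why: Heterogeneous hydrogenation of the disubstituted alkene; the tetrasubstituted C12=C13 alkene should not react at one atmosphere.

Step 26
Reactants: 33 saturated (S)-carbinol
Product: 34 target CNP0221997.1: N-methyl tetracyclic triol (C6–CH2OH, C18–OH, (3′S)-3′-hydroxypentyl on C6)
Conditions: LiAlH4 (excess), THF, reflux; aqueous NaOH work-up
Reagents that add atoms: none
Why: Global hydride reduction cleaves both pivalates to the primary alcohols and reduces the methyl carbamate to the N-methyl amine without touching a stereocentre.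

Compound list
1 | isoprene | C=CC(C)=C | starting material
2 | (E)-1,4-dibromo-2-methylbut-2-ene | BrC/C(C)=C/CBr | intermediate
3 | 2-(bromomethyl)buta-1,3-diene | BrCC(=C)C=C | intermediate
4 | methyl 4-oxopiperidine-3-carboxylate hydrochloride | COC(=O)C1CNCCC1=O.Cl | starting material
5 | dimethyl 4-oxopiperidine-1,3-dicarboxylate | COC(=O)N1CCC(=O)C(C(=O)OC)C1 | intermediate
6 | L-valine tert-butyl ester hydrochloride | CC(C)[C@H](N)C(=O)OC(C)(C)C.Cl | starting material
7 | dimethyl 4-{[(2S)-1-tert-butoxy-3-methyl-1-oxobutan-2-yl]amino}-5,6-dihydropyridine-1,3(2H)-dicarboxylate | COC(=O)N1CCC(N[C@@H](C(C)C)C(=O)OC(C)(C)C)=C(C(=O)OC)C1 | intermediate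
8 | C21-alkylated valine imine (not isolated) | COC(=O)N1CCC(=N[C@@H](C(C)C)C(=O)OC(C)(C)C)[C@@](C(=O)OC)(CC(=C)C=C)C1 | intermediate
9 | dimethyl (3R)-3-(2-methylidenebut-3-en-1-yl)-4-oxopiperidine-1,3-dicarboxylate | COC(=O)N1CCC(=O)[C@@](C(=O)OC)(CC(=C)C=C)C1 | intermediate
10 | dimethyl (6R)-6-(2-methylidenebut-3-en-1-yl)-1,4-dioxa-8-azaspiro[4.5]decane-6,8-dicarboxylate | COC(=O)N1CCC2(OCCO2)[C@@](C(=O)OC)(CC(=C)C=C)C1 | intermediate
11 | neopentyl aldehyde, methyl (6S)-6-formyl-6-(2-methylidenebut-3-en-1-yl)-1,4-dioxa-8-azaspiro[4.5]decane-8-carboxylate (not isolated) | COC(=O)N1CCC2(OCCO2)[C@@](C=O)(CC(=C)C=C)C1 | intermediate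
12 | methyl (6R)-6-ethynyl-6-(2-methylidenebut-3-en-1-yl)-1,4-dioxa-8-azaspiro[4.5]decane-8-carboxylate | COC(=O)N1CCC2(OCCO2)[C@@](C#C)(CC(=C)C=C)C1 | intermediate
13 | (2-bromoethoxy)(tert-butyl)diphenylsilane | CC(C)(C)[Si](OCCBr)(c1ccccc1)c1ccccc1 | starting material
14 | methyl (6R)-6-{4-[(tert-butyldiphenylsilyl)oxy]but-1-yn-1-yl}-6-(2-methylidenebut-3-en-1-yl)-1,4-dioxa-8-azaspiro[4.5]decane-8-carboxylate | COC(=O)N1CCC2(OCCO2)[C@@](C#CCCO[Si](c3ccccc3)(c3ccccc3)C(C)(C)C)(CC(=C)C=C)C1 | intermediate
15 | methyl (3R)-3-{4-[(tert-butyldiphenylsilyl)oxy]but-1-yn-1-yl}-3-(2-methylidenebut-3-en-1-yl)-4-oxopiperidine-1-carboxylate | COC(=O)N1CCC(=O)[C@@](C#CCCO[Si](c2ccccc2)(c2ccccc2)C(C)(C)C)(CC(=C)C=C)C1 | intermediate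
16 | spiro enone (rings A and B closed; C16 ketone; C17 methylidene; H14 anti to C6) | COC(=O)N1CCC(=O)[C@]2(C1)CC(=C)[C@@H]3CC(=O)C(CCO[Si](c4ccccc4)(c4ccccc4)C(C)(C)C)=C23 | intermediate
17 | spiro enone alcohol (C6 carbinol, both epimers) | COC(=O)N1CCC(O)[C@]2(C1)CC(=C)[C@@H]3CC(=O)C(CCO[Si](c4ccccc4)(c4ccccc4)C(C)(C)C)=C23 | intermediate
18 | C16 dithiolane | COC(=O)N1CCC(O)[C@]2(C1)CC(=C)[C@@H]3CC4(SCCS4)C(CCO[Si](c5ccccc5)(c5ccccc5)C(C)(C)C)=C23 | intermediate
19 | B-alkyl-9-BBN adduct at C18 (not isolated) | COC(=O)N1CCC(O)[C@]2(C1)C[C@H](CB4C5CCCC4CCC5)[C@@H]3CC6(SCCS6)C(CCO[Si](c7ccccc7)(c7ccccc7)C(C)(C)C)=C23 | intermediate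
20 | C6,C18 diol (H17 cis to H14) | COC(=O)N1CCC(O)[C@]2(C1)C[C@H](CO)[C@@H]3CC4(SCCS4)C(CCO[Si](c5ccccc5)(c5ccccc5)C(C)(C)C)=C23 | intermediate
21 | C18 pivalate of 20 | COC(=O)N1CCC(O)[C@]2(C1)C[C@H](COC(=O)C(C)(C)C)[C@@H]3CC4(SCCS4)C(CCO[Si](c5ccccc5)(c5ccccc5)C(C)(C)C)=C23 | intermediate
22 | C16-deoxy alcohol | COC(=O)N1CCC(O)[C@]2(C1)C[C@H](COC(=O)C(C)(C)C)[C@@H]3CCC(CCO[Si](c4ccccc4)(c4ccccc4)C(C)(C)C)=C23 | intermediate
23 | C6 ketone | COC(=O)N1CCC(=O)[C@]2(C1)C[C@H](COC(=O)C(C)(C)C)[C@@H]3CCC(CCO[Si](c4ccccc4)(c4ccccc4)C(C)(C)C)=C23 | intermediate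
24 | C10 alcohol | COC(=O)N1CCC(=O)[C@]2(C1)C[C@H](COC(=O)C(C)(C)C)[C@@H]3CCC(CCO)=C23 | intermediate
25 | C10 iodide | COC(=O)N1CCC(=O)[C@]2(C1)C[C@H](COC(=O)C(C)(C)C)[C@@H]3CCC(CCI)=C23 | intermediate
26 | tetracyclic ketone (ring C closed) | O=C1[C@H]2CCC3=C4[C@@H](CC3)[C@@H](COC(=O)C(C)(C)C)C[C@]41CN(C(=O)OC)C2 | intermediate
27 | methyl enol ether at C6 (not isolated) | COC=C1[C@H]2CCC3=C4[C@@H](CC3)[C@@H](COC(=O)C(C)(C)C)C[C@]41CN(C(=O)OC)C2 | intermediate
28 | C6 aldehyde (both C6 epimers) | O=CC1[C@H]2CCC3=C4[C@@H](CC3)[C@@H](COC(=O)C(C)(C)C)C[C@]41CN(C(=O)OC)C2 | intermediate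
29 | hydroxymethyl aldehyde (quaternary C6) | O=C[C@]1(CO)[C@H]2CCC3=C4[C@@H](CC3)[C@@H](COC(=O)C(C)(C)C)C[C@]41CN(C(=O)OC)C2 | intermediate
30 | bis-pivalate aldehyde | O=C[C@]1(COC(=O)C(C)(C)C)[C@H]2CCC3=C4[C@@H](CC3)[C@@H](COC(=O)C(C)(C)C)C[C@]41CN(C(=O)OC)C2 | intermediate
31 | (E)-enone | CCC(=O)/C=C/[C@]1(COC(=O)C(C)(C)C)[C@H]2CCC3=C4[C@@H](CC3)[C@@H](COC(=O)C(C)(C)C)C[C@]41CN(C(=O)OC)C2 | intermediate
32 | (S)-allylic alcohol | CC[C@H](O)/C=C/[C@]1(COC(=O)C(C)(C)C)[C@H]2CCC3=C4[C@@H](CC3)[C@@H](COC(=O)C(C)(C)C)C[C@]41CN(C(=O)OC)C2 | intermediate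
33 | saturated (S)-carbinol, bis-pivalate carbamate | CC[C@H](O)CC[C@]1(COC(=O)C(C)(C)C)[C@H]2CCC3=C4[C@@H](CC3)[C@@H](COC(=O)C(C)(C)C)C[C@]41CN(C(=O)OC)C2 | intermediate
34 | target CNP0221997.1 | CC[C@H](O)CC[C@]1(CO)[C@H]2CCC3=C4[C@@H](CC3)[C@@H](CO)C[C@]41CN(C)C2 | target

Total step count: 26. Longest linear sequence: 24 steps (4 → 34, steps 3–26; the two-step preparation of 3 runs in parallel).

Steps most likely to fail

Step 10. The process at risk is weak facial discrimination at C14 during oxidative cyclisation, because the two flanks of the spiro carbon differ only modestly in size. The fallback replaces kinetic by thermodynamic control. It sets out from 15, cyclised as in step 10. The unwanted ring-fusion isomer, C14-epimeric spiro enone F1, is separated and equilibrated through its extended dienolate (1,8-diazabicyclo[5.4.0]undec-7-ene, toluene, 80 °C; γ-deprotonation at C14 and reprotonation). The mixture is re-chromatographed and F1 recycled, so that the material converges on 16.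

Step 21. The process at risk is attack of formaldehyde on the C6 enolate from the piperidine face instead of the carbocyclic face, made worse by slow enolisation of the hindered aldehyde. The fallback exchanges the roles of the two C6 substituents, so that this same facial preference gives the correct centre. It sets out from 28. Base-catalysed Michael addition (KOtBu cat., THF, −20 °C) to pent-1-yn-3-one gives the keto-enal F2, in which the side chain has entered from the piperidine face and the formyl group is the future CH2OH. Corey–Bakshi–Shibata reduction with the same (R)-oxazaborole and excess catecholborane reduces both carbonyls to the (S)-allylic alcohol diol F3. Hydrogenation over Pd on carbon gives the saturated diol F4. LiAlH4 in refluxing THF then cleaves the C18 pivalate and reduces the carbamate, which rejoins the route at 34.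

Step 20. The process at risk is sluggish addition of the bulky phosphorus ylide to the C6 carbonyl, which is flanked by quaternary C21 and tertiary C9. The fallback is a one-carbon homologation through a sulfur ylide. It sets out from 26. Corey–Chaykovsky methylenation (trimethylsulfonium iodide, KOtBu, DMSO/THF, 0 → 25 °C) gives the C6 spiro-epoxide F5. BF3·OEt2 (cat.) in CH2Cl2 at −78 °C opens the epoxide at C6, and the 1,2-hydride shift (Meinwald rearrangement) returns the route to 28.

Further compounds
F1 | step 10 | C14-epimeric spiro enone (H14 on the ring A face of C6) | COC(=O)N1CCC(=O)[C@]2(C1)CC(=C)[C@H]3CC(=O)C(CCO[Si](c4ccccc4)(c4ccccc4)C(C)(C)C)=C23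
F2 | step 21 | keto-enal: quaternary C6 bearing CHO and (E)-3-oxopent-1-enyl, C18 pivalate | CCC(=O)/C=C/[C@]1(C=O)[C@H]2CCC3=C4[C@@H](CC3)[C@@H](COC(=O)C(C)(C)C)C[C@]41CN(C(=O)OC)C2
F3 | step 21 | (S)-allylic alcohol diol: C6–CH2OH and (E,3S)-3-hydroxypent-1-enyl on C6, C18 pivalate | CC[C@H](O)/C=C/[C@]1(CO)[C@H]2CCC3=C4[C@@H](CC3)[C@@H](COC(=O)C(C)(C)C)C[C@]41CN(C(=O)OC)C2
F4 | step 21 | saturated diol: C6–CH2OH and (3S)-3-hydroxypentyl on C6, C18 pivalate, N-methoxycarbonyl | CC[C@H](O)CC[C@]1(CO)[C@H]2CCC3=C4[C@@H](CC3)[C@@H](COC(=O)C(C)(C)C)C[C@]41CN(C(=O)OC)C2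
F5 | step 20 | C6 spiro-epoxide of 26 (oxirane CH2–O on C6, either epimer) | C15(CO5)[C@H]2CCC3=C4[C@@H](CC3)[C@@H](COC(=O)C(C)(C)C)C[C@]41CN(C(=O)OC)C2
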